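**Retrosynthetic overview**
- The acyl chain C1–C23 is cut at C14–C15 by a crossed (mixed) Kolbe electrolysis, that is, anodic decarboxylative radical–radical coupling of decanoic acid (C9 radical) with the mono(2-phenylethyl) ester of pentadecanedioic acid (C14 radical).
- Enabling feature: C14 and C15 are unbranched CH2 carbons in an unfunctionalised polymethylene chain, so both radicals are primary and hard to over-oxidise. The ester C1(=O)–O is thirteen carbons from C14, and the benzene ring is insulated by an OCH2CH2 spacer.
- The half-ester comes from the cheap 16-membered macrolactone pentadecanolide. Its ring differentiates the two chain ends: it is opened with 2-phenylethanol, then the freed CH2OH is oxidised to CO2H.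
- No ring is formed. The benzene ring is purchased and the temporary macrolactone ring is opened in step 1.

Key step: step 3

Remark on the chemistry: the target has no stereocentre and no stereogenic double bond, so it is achiral and no step needs stereocontrol.

**Step 1**
Reactants: 1 pentadecanolide (oxacyclohexadecan-2-one); 2 2-phenylethanol (excess)
Product: 3 2-phenylethyl 15-hydroxypentadecanoate
Conditions: 2 (10 equiv, as solvent), p-TsOH·H2O (cat.), 90 °C; aq. NaHCO3 wash, then excess 2 removed by short-path distillation
Reagents that add atoms: none
Why: In this acid-catalysed transesterification (ring-opening alcoholysis of a lactone), the large excess of the primary alcohol should drive the equilibrium to the open hydroxy ester and suppress attack by the liberated chain hydroxyl.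

**Step 2**
Reactants: 3 2-phenylethyl 15-hydroxypentadecanoate
Product: 5 15-oxo-15-(2-phenylethoxy)pentadecanoic acid, via 2-phenylethyl 15-oxopentadecanoate 4 (not isolated)
Conditions: TEMPO (0.2 equiv), PhI(OAc)2 (2.2 equiv), CH2Cl2/MeCN/H2O, rt
Reagents that add atoms: water, O
Why: In this oxoammonium-mediated (TEMPO/PhI(OAc)2) oxidation, the primary alcohol goes to the aldehyde, whose hydrate is oxidised on to the acid, and the mild, near-neutral medium should leave the ester and the phenethyl CH2 groups untouched.

**Step 3**
Reactants: 5 15-oxo-15-(2-phenylethoxy)pentadecanoic acid; 6 decanoic acid (5 equiv)
Product: 9 2-phenylethyl tricosanoate, via nonyl radical 7 (not isolated), via 13-[(2-phenylethoxy)carbonyl]tridecyl radical 8 (not isolated)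
Conditions: Pt anode / Pt cathode, undivided cell, KOH (5–10 mol % of total acid), MeOH with a hexane overlayer, constant current at high density (about 150–250 mA cm⁻²), 40–45 °C, stopped while the solution is still weakly acidic; chromatography on SiO2
Reagents that add atoms: none
Why: This is a crossed Kolbe electrolysis, classical for pairing a fatty acid with a dicarboxylic acid half-ester, in which both carboxylates are oxidised by one electron at platinum, lose CO2, and the primary radicals 7 and 8, formed at high concentration at the anode surface, combine to make the C14–C15 bond while protons are reduced to hydrogen at the cathode. High current density, partial neutralisation and smooth platinum favour the radical pathway, and because neither radical carries an α-branch or α-heteroatom, further oxidation to a cation (the Hofer–Moest pathway) should stay minor. Cross-selectivity is statistical, so the cheap acid 6 is used in excess to consume most of 8 in the crossed coupling. The three coupling products carry zero (octadecane), one (9) and two ester groups, so they should separate easily on silica. The adsorbed carboxylate layer at the anode should shield the distant benzene ring from oxidation, and the weakly acidic bulk medium should prevent methanolysis of the phenethyl ester. No ring is closed and no stereocentre is created.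

**Compound list**
1 | pentadecanolide (oxacyclohexadecan-2-one) | O=C1CCCCCCCCCCCCCCO1 | starting material
2 | 2-phenylethanol | OCCc1ccccc1 | starting material
3 | 2-phenylethyl 15-hydroxypentadecanoate | OCCCCCCCCCCCCCCC(=O)OCCc1ccccc1 | intermediate
4 | 2-phenylethyl 15-oxopentadecanoate (aldehyde, not isolated) | O=CCCCCCCCCCCCCCC(=O)OCCc1ccccc1 | intermediate
5 | 15-oxo-15-(2-phenylethoxy)pentadecanoic acid (pentadecanedioic acid mono(2-phenylethyl) ester) | OC(=O)CCCCCCCCCCCCCC(=O)OCCc1ccccc1 | intermediate
6 | decanoic acid | CCCCCCCCCC(=O)O | starting material
7 | nonyl radical (not isolated) | CCCCCCCC[CH2] | intermediate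
8 | 13-[(2-phenylethoxy)carbonyl]tridecyl radical (not isolated) | [CH2]CCCCCCCCCCCCC(=O)OCCc1ccccc1 | intermediate
9 | 2-phenylethyl tricosanoate (achiral) | CCCCCCCCCCCCCCCCCCCCCCC(=O)OCCc1ccccc1 | target

**Total step count:** 3
**Longest linear sequence:** 3 (1 → 3 → 5 → 9)

**Steps most likely to fail, with fallbacks**

1. Step 3.
   - Risks: statistical homocoupling may take much of the half-ester, waxy products may foul the anode, and some methanolysis of the ester or anodic attack on the arene may occur.
   - Fallback (a metal-catalysed decarboxylative cross-coupling instead of electrolysis), setting out from 5: the acid is condensed with N-hydroxyphthalimide (DIC, cat. DMAP, CH2Cl2) to give the redox-active ester 1,3-dioxoisoindolin-2-yl 2-phenylethyl pentadecanedioate F1.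
   - Nonylzinc bromide F2 is prepared from 1-bromononane and activated zinc in THF.
   - A Ni-catalysed decarboxylative alkyl–alkyl Negishi coupling of F1 with F2 (NiCl2·glyme, 4,4'-di-tert-butyl-2,2'-bipyridine, THF/DMF, rt) forms the same C14–C15 bond selectively and returns to the route at 9.

2. Step 1.
   - Risks: the lactone may open incompletely, and the liberated hydroxyl may compete with 2-phenylethanol to give oligoesters.
   - Fallback (the ester is made by alkylation at oxygen instead of acyl substitution), setting out from 1: saponification (KOH, aq. EtOH, then HCl) gives 15-hydroxypentadecanoic acid F3.
   - The caesium carboxylate of F3 is alkylated with (2-bromoethyl)benzene (Cs2CO3, DMF, rt). The carboxylate reacts in preference to the neutral hydroxyl, and the route is rejoined at 3.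

3. Step 2.
   - Risks: the oxidation may stall at the aldehyde stage, a dimeric ester may form through the hemiacetal of aldehyde and unreacted alcohol, and the waxy substrate may dissolve poorly in the aqueous medium.
   - Fallback (no oxidation at all), setting out from 2: purchased pentadecanedioic acid F4, used in threefold excess, is mono-esterified with 2 under Fischer conditions (cat. p-TsOH, toluene, Dean–Stark).
   - Unreacted diacid is removed by filtration or base extraction and recycled, and the route is rejoined at 5, bypassing steps 1 and 2.

**Further compounds**
F1 | step 3 | 1,3-dioxoisoindolin-2-yl 2-phenylethyl pentadecanedioate (N-hydroxyphthalimide ester of 5) | O=C(ON1C(=O)c2ccccc2C1=O)CCCCCCCCCCCCCC(=O)OCCc1ccccc1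
F2 | step 3 | nonylzinc bromide | CCCCCCCCC[Zn]Br
F3 | step 1 | 15-hydroxypentadecanoic acid | OCCCCCCCCCCCCCCC(=O)O
F4 | step 2 | pentadecanedioic acid (purchased) | OC(=O)CCCCCCCCCCCCCC(=O)O
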